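**Plan**
1. One skeletal cut only: the C5'(ring B)–CH2 bond, giving natural (S)-eriodictyol and a C10 allylic carbonate made from geraniol; all other cuts are O-protecting groups.
2. Side chain: geraniol → methyl carbonate → Markovnikov hydration of the remote 6,7-alkene (4). Flavanone: O3'/O4' are tied into a temporary 2-ethoxy-1,3-dioxole ring (cyclic orthoformate), then O7 is silylated (7).
3. The halves are joined in one flask: Ir-catalysed C5'–H borylation, then base-free Pd allyl–aryl coupling; buffered fluoride and dilute acid then remove TIPS and the orthoester.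
4. Enabling feature: with O3'/O4' held back in the dioxole, C5'–H of ring B is the only unflanked aromatic C–H. C2' lies between C1' and O3', C6' is next to the branched chromanone C2, and C6/C8 of ring A lie between two oxygens, so the catechol itself steers the metal to the right carbon.
5. Stereochemistry: C2 (S) comes from the chiral pool and never meets free base; the E-alkene comes from geraniol and is retained in the π-allyl coupling.

Key step: step 5

Assumption: (S)-eriodictyol (natural (–)-eriodictyol) is taken as a commercial, enantiopure starting material. Compounds 6–11 carry a temporary stereocentre at the orthoester carbon and are handled as mixtures of both epimers (that centre is left undefined in the SMILES); it disappears in step 6.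

**Step 1**
Reactants: 1 geraniol
Product: 2 geranyl methyl carbonate
Conditions: ClCO2Me, pyridine, CH2Cl2, 0 °C to rt
Reagents that add atoms: methyl chloroformate, COC(=O)Cl
Why: Acylation of a primary allylic alcohol with a chloroformate (carbonate formation) is routine and leaves both alkenes and the E geometry untouched.

**Step 2**
Reactants: 2 geranyl methyl carbonate
Product: 4 methyl (2E)-7-hydroxy-3,7-dimethyloct-2-en-1-yl carbonate, via organomercurial 3 (not isolated)
Conditions: Hg(OAc)2 (1.0 equiv), THF–H2O 1:1, 0 °C to rt; then NaBH4, 3 M aq NaOH, 0 °C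
Reagents that add atoms: water, O
Why: Oxymercuration–demercuration (Markovnikov hydration) should take the electron-richer remote 6,7-alkene because the 2,3-alkene is deactivated by the allylic carbonate, as is known for geranyl acetate; the C6 centre of 3 vanishes on C–Hg reduction and the E-alkene is untouched.

**Step 3**
Reactants: 5 (S)-eriodictyol
Product: 6 (2S)-2-(2-ethoxy-1,3-benzodioxol-5-yl)-5,7-dihydroxychroman-4-one
Conditions: HC(OEt)3 (1.5 equiv), PPTS (5 mol %), THF–toluene 1:2, 4 Å MS, 80 °C; Et3N quench, Et3N-washed silica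
Reagents that add atoms: triethyl orthoformate, CCOC(OCC)OCC
Why: Acid-catalysed orthoester exchange closes a five-membered 1,3-dioxole only on the vicinal 3',4'-diol (chelate effect), whereas the isolated 5- and 7-phenols can form only labile mixed orthoesters that revert on work-up; the weak acid leaves C2 alone and the new orthoester carbon forms without control (both epimers carried on).

**Step 4**
Reactants: 6 (2S)-2-(2-ethoxy-1,3-benzodioxol-5-yl)-5,7-dihydroxychroman-4-one
Product: 7 (2S)-2-(2-ethoxy-1,3-benzodioxol-5-yl)-5-hydroxy-7-(triisopropylsilyloxy)chroman-4-one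
Conditions: TIPSCl (1.1 equiv), imidazole, DMF, 0 °C to rt
Reagents that add atoms: triisopropylsilyl chloride, CC(C)[Si](Cl)(C(C)C)C(C)C
Why: Silylation of the most acidic, unchelated phenol (O7) with a silyl chloride and imidazole is standard for 5,7-dihydroxyflavanones; the 5-OH stays hydrogen-bonded to C4=O and free, and the bulky TIPS group later shields C6 and C8.

**Step 5**
Reactants: 7 (2S)-2-(2-ethoxy-1,3-benzodioxol-5-yl)-5-hydroxy-7-(triisopropylsilyloxy)chroman-4-one; 4 methyl (2E)-7-hydroxy-3,7-dimethyloct-2-en-1-yl carbonate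
Product: 10 7-O-TIPS-3',4'-O-(ethoxymethylidene)propolin B, via O,C-diboryl flavanone 8 (not isolated), via O-boryl coupled flavanone 9 (not isolated)
Conditions: [Ir(OMe)(cod)]2 (2 mol %), dtbpy (4 mol %), B2pin2 (1.2 equiv), THF, 60 °C; volatiles removed; then 4 (1.3 equiv), Pd(PPh3)4 (5 mol %), THF, 45 °C; pH 7 buffer work-up
Reagents that add atoms: none
Why: An Ir(III) tris(boryl)–dtbpy complex should first O-borylate the chelated 5-OH and then cleave the least hindered aromatic C–H bond, C5'–H, which is ortho only to the tied-back dioxole oxygen O4', whereas C2' (between C1' and O3'), C6' (next to the branched chromanone C2) and C6/C8 of ring A (each between two oxygens, one carrying TIPS) are shielded; the closest known reaction is the sterically governed Ir C–H borylation of 1,3-benzodioxoles ortho to oxygen. Pd(0) then ionises the allylic carbonate of 4 with loss of CO2 to a π-allyl-Pd methoxide, the Pd–OMe group triggers aryl transfer from boron in 8 without added base, and reductive elimination at the unsubstituted allyl terminus forms the C5'–CH2 bond (base-free Suzuki–Miyaura coupling of aryl boronates with allylic carbonates). No ring is closed and no stereocentre is formed; C2 (S) is a spectator because no free base is present that could open the pyranone by retro-oxa-Michael reaction. The E geometry should be kept because syn/anti exchange of the π-allyl would need a tertiary σ-Pd–C species, and linear rather than branched coupling follows from bond formation at the CH2 terminus with PPh3 as ligand. The tertiary alcohol of 4 is too poor a nucleophile to compete for the π-allyl, and the 5-O-boryl ester of 9 is cleaved in the neutral aqueous work-up.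

**Step 6**
Reactants: 10 7-O-TIPS-3',4'-O-(ethoxymethylidene)propolin B
Product: 13 propolin B, via desilylated orthoformate 11 (not isolated), via 3'-O-formyl propolin B 12 (not isolated)
Conditions: TBAF (1.2 equiv), AcOH (1.5 equiv), THF, 0 °C; then AcOH–H2O added (THF/AcOH/H2O 2:2:1), rt; degassed aq NaHCO3 work-up
Reagents that add atoms: none
Why: Acetic acid-buffered fluoride cleaves the aryl silyl ether without building up free phenoxide base (no retro-oxa-Michael racemisation), and aqueous acetic acid hydrolyses the cyclic orthoformate through the catechol monoformate; this standard silyl ether and orthoester deprotection is far too mild to protonate the trisubstituted alkene or ionise the tertiary alcohol.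

**Compound list**
1 | geraniol, (2E)-3,7-dimethylocta-2,6-dien-1-ol | CC(C)=CCC/C(C)=C/CO | starting material
2 | geranyl methyl carbonate | CC(C)=CCC/C(C)=C/COC(=O)OC | intermediate
3 | (2E)-6-(acetoxymercurio)-7-hydroxy-3,7-dimethyloct-2-en-1-yl methyl carbonate, racemic at C6 (formed in the flask, not isolated) | C/C(=C\COC(=O)OC)CCC([Hg]OC(C)=O)C(C)(C)O | intermediate
4 | methyl (2E)-7-hydroxy-3,7-dimethyloct-2-en-1-yl carbonate | C/C(=C\COC(=O)OC)CCCC(C)(C)O | intermediate
5 | (S)-eriodictyol, (2S)-2-(3,4-dihydroxyphenyl)-5,7-dihydroxychroman-4-one | Oc1ccc([C@@H]2CC(=O)c3c(O)cc(O)cc3O2)cc1O | starting material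
6 | (2S)-2-(2-ethoxy-1,3-benzodioxol-5-yl)-5,7-dihydroxychroman-4-one (both epimers at the orthoester carbon) | CCOC1Oc2ccc([C@@H]3CC(=O)c4c(O)cc(O)cc4O3)cc2O1 | intermediate
7 | (2S)-2-(2-ethoxy-1,3-benzodioxol-5-yl)-5-hydroxy-7-(triisopropylsilyloxy)chroman-4-one (both orthoester epimers) | CCOC1Oc2ccc([C@@H]3CC(=O)c4c(O)cc(O[Si](C(C)C)(C(C)C)C(C)C)cc4O3)cc2O1 | intermediate
8 | O,C-diboryl flavanone: 7 with Bpin on O5 and on C7 of the benzodioxole (= C5' of ring B) (formed in the flask, not isolated) | CCOC1Oc2c(B3OC(C)(C)C(C)(C)O3)cc([C@@H]3CC(=O)c4c(OB5OC(C)(C)C(C)(C)O5)cc(O[Si](C(C)C)(C(C)C)C(C)C)cc4O3)cc2O1 | intermediate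
9 | O-boryl coupled flavanone: 10 with Bpin on O5 (formed in the flask, not isolated) | CCOC1Oc2c(C/C=C(\C)CCCC(C)(C)O)cc([C@@H]3CC(=O)c4c(OB5OC(C)(C)C(C)(C)O5)cc(O[Si](C(C)C)(C(C)C)C(C)C)cc4O3)cc2O1 | intermediate
10 | (2S)-2-{2-ethoxy-7-[(2E)-7-hydroxy-3,7-dimethyloct-2-en-1-yl]-1,3-benzodioxol-5-yl}-5-hydroxy-7-(triisopropylsilyloxy)chroman-4-one (both orthoester epimers) | CCOC1Oc2c(C/C=C(\C)CCCC(C)(C)O)cc([C@@H]3CC(=O)c4c(O)cc(O[Si](C(C)C)(C(C)C)C(C)C)cc4O3)cc2O1 | intermediate
11 | (2S)-2-{2-ethoxy-7-[(2E)-7-hydroxy-3,7-dimethyloct-2-en-1-yl]-1,3-benzodioxol-5-yl}-5,7-dihydroxychroman-4-one (formed in the flask, not isolated) | CCOC1Oc2c(C/C=C(\C)CCCC(C)(C)O)cc([C@@H]3CC(=O)c4c(O)cc(O)cc4O3)cc2O1 | intermediate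
12 | 3'-O-formyl propolin B, in equilibrium with its 4'-O-formyl isomer by acyl shift (formed in the flask, not isolated) | C/C(=C\Cc1cc([C@@H]2CC(=O)c3c(O)cc(O)cc3O2)cc(OC=O)c1O)CCCC(C)(C)O | intermediate
13 | propolin B, (2S)-2-{3,4-dihydroxy-5-[(2E)-7-hydroxy-3,7-dimethyloct-2-en-1-yl]phenyl}-5,7-dihydroxychroman-4-one | C/C(=C\Cc1cc([C@@H]2CC(=O)c3c(O)cc(O)cc3O2)cc(O)c1O)CCCC(C)(C)O | target

**Count**
Total steps: 6. Longest linear sequence: 4 steps (5 → 6 → 7 → 10 → 13; the side-chain line 1 → 2 → 4 → 10 → 13 is equally long).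

**Steps most likely to fail**

Step 5. What may go wrong: loss of site control or hydroboration of the boron-chelated C4 carbonyl during C–H borylation of the fully functionalised flavanone, carry-over of boron residues into the palladium stage, or alkoxide-triggered opening of the pyranone with racemisation at C2. Fallback (sets out from 4, returns at 10): the aryl–CH2 bond would be made on a simple arene and C2 set by catalyst control instead of the chiral pool. Commercial 4-bromocatechol with HC(OEt)3/PPTS should give 5-bromo-2-ethoxy-1,3-benzodioxole F1. Ir-catalysed borylation (ortho to the dioxole oxygen, meta to Br) should give 5-bromo-2-ethoxy-7-(pinacolboryl)-1,3-benzodioxole F2. Pd(PPh3)4-catalysed coupling of F2 with 4 at 45 °C, where the C–Br bond stays intact, should give the bromoarene (E)-8-(6-bromo-2-ethoxy-1,3-benzodioxol-4-yl)-2,6-dimethyloct-6-en-2-ol F3. Miyaura-type borylation with B2(OH)4, KOAc and a Pd–XPhos catalyst in EtOH should give the arylboronic acid F4. Commercial 5,7-dihydroxychromone with TIPSCl/imidazole should give 5-hydroxy-7-(triisopropylsilyloxy)chromone F5. Rh(I)/chiral bisphosphine-catalysed asymmetric 1,4-addition of F4 to F5 in toluene–water at rt, with the ligand enantiomer that delivers 2S, should give 10.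

Step 3. What may go wrong: capture of the free 7-OH as a mixed orthoester, incomplete ring closure in a solvent that dissolves the tetraphenol poorly, and hydrolysis of the acid-labile orthoester during purification. Fallback (sets out from 5, returns at 7): the order of protection would be inverted. The most acidic phenol is silylated first (TIPSCl 1.0 equiv, iPr2NEt, DMF, –20 °C) to give (2S)-7-O-TIPS-eriodictyol F6. The dioxole is then closed on this toluene-soluble substrate, which has no second reactive phenol, with HC(OEt)3/PPTS and azeotropic removal of ethanol, to give 7.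

Step 6. What may go wrong: acid-promoted addition of the freed 4'-OH to the trisubstituted alkene (chroman formation) or ionisation of the tertiary alcohol during orthoester hydrolysis, and air oxidation of the free catechol. Fallback (sets out from 5 by way of F6 above, returns at 13): the catechol would be held back in a fluoride-labile ring so that no acid is needed at the end. F6 with tBu2Si(OTf)2 and 2,6-lutidine in CH2Cl2 at 0 °C should give the 3',4'-O-di-tert-butylsilylene derivative F7, a five-membered 1,3,2-dioxasilole expected to give the same site control. The borylation/coupling of step 5 would then pass through the O,C-diboryl compound F8 (not isolated) and the O-boryl coupled compound F9 (not isolated) to the silylene-protected coupled flavanone F10. One treatment with TBAF/AcOH in THF at 0 °C should remove both silicon groups and give 13.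

**Further compounds**
F1 | step 5 | 5-bromo-2-ethoxy-1,3-benzodioxole (racemic) | CCOC1Oc2ccc(Br)cc2O1
F2 | step 5 | 5-bromo-2-ethoxy-7-(4,4,5,5-tetramethyl-1,3,2-dioxaborolan-2-yl)-1,3-benzodioxole | CCOC1Oc2cc(Br)cc(B3OC(C)(C)C(C)(C)O3)c2O1
F3 | step 5 | (E)-8-(6-bromo-2-ethoxy-1,3-benzodioxol-4-yl)-2,6-dimethyloct-6-en-2-ol | CCOC1Oc2cc(Br)cc(C/C=C(\C)CCCC(C)(C)O)c2O1
F4 | step 5 | {2-ethoxy-7-[(2E)-7-hydroxy-3,7-dimethyloct-2-en-1-yl]-1,3-benzodioxol-5-yl}boronic acid | CCOC1Oc2cc(B(O)O)cc(C/C=C(\C)CCCC(C)(C)O)c2O1
F5 | step 5 | 5-hydroxy-7-(triisopropylsilyloxy)-4H-chromen-4-one | O=c1ccoc2cc(O[Si](C(C)C)(C(C)C)C(C)C)cc(O)c12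
F6 | step 3 | (2S)-2-(3,4-dihydroxyphenyl)-5-hydroxy-7-(triisopropylsilyloxy)chroman-4-one | Oc1ccc([C@@H]2CC(=O)c3c(O)cc(O[Si](C(C)C)(C(C)C)C(C)C)cc3O2)cc1O
F7 | step 6 | (2S)-2-(2,2-di-tert-butyl-1,3,2-benzodioxasilol-5-yl)-5-hydroxy-7-(triisopropylsilyloxy)chroman-4-one | CC(C)(C)[Si]1(C(C)(C)C)Oc2ccc([C@@H]3CC(=O)c4c(O)cc(O[Si](C(C)C)(C(C)C)C(C)C)cc4O3)cc2O1
F8 | step 6 | F7 with Bpin on O5 and on C5' of ring B (not isolated) | CC(C)(C)[Si]1(C(C)(C)C)Oc2c(B3OC(C)(C)C(C)(C)O3)cc([C@@H]3CC(=O)c4c(OB5OC(C)(C)C(C)(C)O5)cc(O[Si](C(C)C)(C(C)C)C(C)C)cc4O3)cc2O1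
F9 | step 6 | F10 with Bpin on O5 (not isolated) | CC(C)(C)[Si]1(C(C)(C)C)Oc2c(C/C=C(\C)CCCC(C)(C)O)cc([C@@H]3CC(=O)c4c(OB5OC(C)(C)C(C)(C)O5)cc(O[Si](C(C)C)(C(C)C)C(C)C)cc4O3)cc2O1
F10 | step 6 | (2S)-2-{2,2-di-tert-butyl-7-[(2E)-7-hydroxy-3,7-dimethyloct-2-en-1-yl]-1,3,2-benzodioxasilol-5-yl}-5-hydroxy-7-(triisopropylsilyloxy)chroman-4-one | CC(C)(C)[Si]1(C(C)(C)C)Oc2c(C/C=C(\C)CCCC(C)(C)O)cc([C@@H]3CC(=O)c4c(O)cc(O[Si](C(C)C)(C(C)C)C(C)C)cc4O3)cc2O1
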